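Assumption: the SMILES is read as (1S,2R,4S,5S)-4-bromo-2-[(2S,5R)-5-bromo-2,6,6-trimethyloxan-2-yl]-5-chloro-5-methylcyclohexan-1-ol (OH, oxanyl and ring Br on one face, Cl on the other); the ligand antipode named in step 2 is the one expected to give the drawn sense and is exchanged if the first run shows the opposite; for the step 4 catalyst, whichever antipode gives the drawn sense is meant, as judged from the first run.

**Retrosynthetic overview**
1. 15 ⇐ trans-diaxial bromochloride 14 (thermal diaxial→diequatorial Br/Cl interchange) ⇐ chlorohydrin 13 ⇐ hydroxyl-directed epoxide 12 ⇐ cyclohexenol 11.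
2. 11 ⇐ 9 by inversion of the C1 carbinol (oxidation, bulky hydride).
3. Key disconnection: the oxane O–C6 bond (with C5–Br) of 9 ⇐ diene-diol 8 by catalyst-controlled 6-endo bromoetherification (C–O bond, new method).
4. 8 ⇐ hydroxy ketone 5 + homoprenyl Grignard (chelation); 5 ⇐ dienone 3 by asymmetric conjugate borylation/oxidation; 3 ⇐ isoprene + butynone (Diels–Alder).
5. Ring order: cyclohexene (step 1), then oxane (step 4); the epoxide of step 7 is transient.

Cyclohexane positions below use the target's numbering (C1 OH, C2 oxanyl, C4 Br, C5 Cl/Me).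

**Route**

Step 1
Reactants: 1 isoprene (2-methylbuta-1,3-diene); 2 but-3-yn-2-one
Product: 3 1-(4-methylcyclohexa-1,4-dien-1-yl)ethan-1-one
Conditions: EtAlCl2 (0.2 equiv), isoprene (3 equiv), CH2Cl2, −20 → 0 °C, under argon
Reagents that add atoms: none
Why: Lewis-acid-promoted Diels–Alder reaction of a 2-substituted diene with an ynone gives the "para" 1,4-cyclohexadiene, which already carries the ring alkene where the two halogens will go; no stereocentre is formed.

Step 2
Reactants: 3 1-(4-methylcyclohexa-1,4-dien-1-yl)ethan-1-one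
Product: 5 1-[(1R,6R)-6-hydroxy-4-methylcyclohex-3-en-1-yl]ethan-1-one, via pinacol boronate 4 (not isolated)
Conditions: CuCl (3 mol%), NaOt-Bu (6 mol%), (R)-1-[(S)-2-(diphenylphosphino)ferrocenyl]ethyldicyclohexylphosphine (4 mol%), B2pin2 (1.1 equiv), MeOH (2 equiv), THF, 0 °C → rt; DBU (10 mol%), rt; then NaBO3·4H2O, THF/H2O, 0 °C
Reagents that add atoms: bis(pinacolato)diboron, CC1(C)OB(OC1(C)C)B1OC(C)(C)C(C)(C)O1 (boron of 4); sodium perborate, [Na+].[O-]OB=O (hydroxyl oxygen of 5)
Why: Copper-catalysed enantioselective conjugate borylation of the enone puts boron on one face of the β-carbon (C6, R), base equilibration of the α-centre gives the trans-diequatorial acetyl (C1, R), and perborate oxidation replaces boron by OH with retention.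

Step 3
Reactants: 5 1-[(1R,6R)-6-hydroxy-4-methylcyclohex-3-en-1-yl]ethan-1-one; 6 5-bromo-2-methylpent-2-ene
Product: 8 (1R,2R)-2-[(2S)-2-hydroxy-6-methylhept-5-en-2-yl]-5-methylcyclohex-4-en-1-ol, via Grignard reagent 7 (not isolated)
Conditions: 6, Mg, THF, rt (3 equiv of 7); then 5, THF, −78 → −20 °C; H2O
Reagents that add atoms: magnesium, [Mg] (held only in intermediate 7)
Why: Cram-chelate Grignard addition, in which the magnesium alkoxide of the β-hydroxyl chelates the ketone and the nucleophile enters from the side of the ring C–H, sets the tertiary carbinol as S, the sense known for homoprenyl additions to trans-2-acetylcyclohexanols.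

Step 4
Reactants: 8 (1R,2R)-2-[(2S)-2-hydroxy-6-methylhept-5-en-2-yl]-5-methylcyclohex-4-en-1-ol
Product: 9 (1R,2R)-2-[(2S,5R)-5-bromo-2,6,6-trimethyloxan-2-yl]-5-methylcyclohex-4-en-1-ol
Conditions: NBS (1.1 equiv), N-triflyl thiophosphoramide of 3,3'-bis(2,4,6-triisopropylphenyl)-1,1'-bi-2-naphthol (10 mol%; whichever enantiomer gives the (5R)-oxane), toluene/CH2Cl2 3:1, 4 Å MS, −60 °C, dark
Reagents that add atoms: N-bromosuccinimide, O=C1CCC(=O)N1Br
Why: Proposed new method: the thiophosphoryl sulfur takes Br+ from NBS and passes it inside the chiral pocket to one face of the trialkyl-substituted side-chain alkene (a bromiranium on the ring alkene has no nucleophile in reach and gives Br+ back), and the tertiary hydroxyl opens it at the tertiary carbon (6-endo, Markovnikov) through a chair with cyclohexenyl and Br equatorial and methyl axial, so catalyst and substrate preference both set C5 of the oxane as R, trans to the cyclohexenyl group; the closest known reactions are chiral Lewis-base-catalysed enantioselective bromocyclisations of polyprenoids (carbon-terminated) and of aryl-alkenols, and the racemic BDSB- or TBCO-mediated 6-endo bromoetherifications that build this same bromo-oxane ring, whereas an oxygen-terminated, catalyst-controlled version on a trialkyl alkene with a tertiary alcohol has not been shown.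

Step 5
Reactants: 9 (1R,2R)-2-[(2S,5R)-5-bromo-2,6,6-trimethyloxan-2-yl]-5-methylcyclohex-4-en-1-ol
Product: 10 (2S)-2-[(2S,5R)-5-bromo-2,6,6-trimethyloxan-2-yl]-5-methylcyclohex-4-en-1-one
Conditions: Dess–Martin periodinane (1.3 equiv), pyridine, CH2Cl2, 0 °C
Reagents that add atoms: none
Why: Dess–Martin oxidation erases the C1 centre, which served only as a relay for C2, while the base-free buffered medium leaves C2 (now α to C=O) and the β,γ-alkene untouched.

Step 6
Reactants: 10 (2S)-2-[(2S,5R)-5-bromo-2,6,6-trimethyloxan-2-yl]-5-methylcyclohex-4-en-1-one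
Product: 11 (1S,2R)-2-[(2S,5R)-5-bromo-2,6,6-trimethyloxan-2-yl]-5-methylcyclohex-4-en-1-ol
Conditions: LiBH(s-Bu)3 (1.3 equiv), THF, −78 °C; H2O
Reagents that add atoms: none
Why: Sterically controlled ketone reduction, in which the bulky borohydride attacks along the equatorial path of the 2-substituted cyclohexanone, gives the axial alcohol cis to the equatorial oxanyl group (C1, S).

Step 7
Reactants: 11 (1S,2R)-2-[(2S,5R)-5-bromo-2,6,6-trimethyloxan-2-yl]-5-methylcyclohex-4-en-1-ol
Product: 12 (1R,3S,4R,6S)-4-[(2S,5R)-5-bromo-2,6,6-trimethyloxan-2-yl]-1-methyl-7-oxabicyclo[4.1.0]heptan-3-ol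
Conditions: VO(acac)2 (5 mol%), t-BuOOH (1.5 equiv), CH2Cl2, 0 °C → rt
Reagents that add atoms: tert-butyl hydroperoxide, CC(C)(C)OO
Why: Hydroxyl-directed vanadium/hydroperoxide epoxidation of a homoallylic alcohol delivers oxygen from the face of the axial C1–OH, so the C4–C5 epoxide is cis to OH and to the oxanyl group.

Step 8
Reactants: 12 (1R,3S,4R,6S)-4-[(2S,5R)-5-bromo-2,6,6-trimethyloxan-2-yl]-1-methyl-7-oxabicyclo[4.1.0]heptan-3-ol
Product: 13 (1R,3S,4R,6R)-4-[(2S,5R)-5-bromo-2,6,6-trimethyloxan-2-yl]-6-chloro-1-methylcyclohexane-1,3-diol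
Conditions: LiCl (5 equiv), AcOH (3 equiv), THF, rt
Reagents that add atoms: lithium chloride, [Li+].[Cl-]
Why: Fürst–Plattner (trans-diaxial) epoxide opening, as with trans-limonene oxide, sends chloride to the secondary carbon C4 with inversion and leaves the tertiary C5–OH in place, anti-periplanar to the new C–Cl.

Step 9
Reactants: 13 (1R,3S,4R,6R)-4-[(2S,5R)-5-bromo-2,6,6-trimethyloxan-2-yl]-6-chloro-1-methylcyclohexane-1,3-diol
Product: 15 (1S,2R,4S,5S)-4-bromo-2-[(2S,5R)-5-bromo-2,6,6-trimethyloxan-2-yl]-5-chloro-5-methylcyclohexan-1-ol, via trans-diaxial bromochloride 14 (not isolated)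
Conditions: Me3SiBr (1.5 equiv), CH2Cl2, −30 → 0 °C; aq. NaHCO3 wash; then MeNO2, 70 °C
Reagents that add atoms: bromotrimethylsilane, C[Si](C)(C)Br
Why: SN1 substitution of the tertiary alcohol with anchimeric help from the anti-periplanar C4–Cl (chloronium, retention at C5) gives the trans-diaxial 5-bromo-4-chloro isomer 14, and heating drives the diaxial→diequatorial 1,2-dihalide interchange (each halogen shifts on its own face, inverting C4 and C5) to the more stable trans-diequatorial isomer with secondary Br and tertiary Cl, an isomerisation recalled for trans-diaxial bromochlorides of this terpenoid family.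

**Compound list**
1 | 2-methylbuta-1,3-diene (isoprene) | C=CC(C)=C | starting material
2 | but-3-yn-2-one | CC(=O)C#C | starting material
3 | 1-(4-methylcyclohexa-1,4-dien-1-yl)ethan-1-one | CC(=O)C1=CCC(C)=CC1 | intermediate
4 | 1-[(1R,6R)-4-methyl-6-(4,4,5,5-tetramethyl-1,3,2-dioxaborolan-2-yl)cyclohex-3-en-1-yl]ethan-1-one | CC(=O)[C@@H]1CC=C(C)C[C@H]1B1OC(C)(C)C(C)(C)O1 | intermediate
5 | 1-[(1R,6R)-6-hydroxy-4-methylcyclohex-3-en-1-yl]ethan-1-one | CC(=O)[C@@H]1CC=C(C)C[C@H]1O | intermediate
6 | 5-bromo-2-methylpent-2-ene | CC(C)=CCCBr | starting material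
7 | (4-methylpent-3-en-1-yl)magnesium bromide | CC(C)=CCC[Mg]Br | intermediate
8 | (1R,2R)-2-[(2S)-2-hydroxy-6-methylhept-5-en-2-yl]-5-methylcyclohex-4-en-1-ol | O[C@](C)([C@@H]1CC=C(C)C[C@H]1O)CCC=C(C)C | intermediate
9 | (1R,2R)-2-[(2S,5R)-5-bromo-2,6,6-trimethyloxan-2-yl]-5-methylcyclohex-4-en-1-ol | CC1(C)O[C@](C)([C@@H]2CC=C(C)C[C@H]2O)CC[C@H]1Br | intermediate
10 | (2S)-2-[(2S,5R)-5-bromo-2,6,6-trimethyloxan-2-yl]-5-methylcyclohex-4-en-1-one | CC1(C)O[C@](C)([C@@H]2CC=C(C)CC2=O)CC[C@H]1Br | intermediate
11 | (1S,2R)-2-[(2S,5R)-5-bromo-2,6,6-trimethyloxan-2-yl]-5-methylcyclohex-4-en-1-ol | CC1(C)O[C@](C)([C@@H]2CC=C(C)C[C@@H]2O)CC[C@H]1Br | intermediate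
12 | (1R,3S,4R,6S)-4-[(2S,5R)-5-bromo-2,6,6-trimethyloxan-2-yl]-1-methyl-7-oxabicyclo[4.1.0]heptan-3-ol (epoxide cis to OH) | CC1(C)O[C@](C)([C@@H]2C[C@@H]3O[C@]3(C)C[C@@H]2O)CC[C@H]1Br | intermediate
13 | (1R,3S,4R,6R)-4-[(2S,5R)-5-bromo-2,6,6-trimethyloxan-2-yl]-6-chloro-1-methylcyclohexane-1,3-diol | CC1(C)O[C@](C)([C@@H]2C[C@@H](Cl)[C@](C)(O)C[C@@H]2O)CC[C@H]1Br | intermediate
14 | (1S,2R,4R,5R)-5-bromo-2-[(2S,5R)-5-bromo-2,6,6-trimethyloxan-2-yl]-4-chloro-5-methylcyclohexan-1-ol | CC1(C)O[C@](C)([C@@H]2C[C@@H](Cl)[C@](C)(Br)C[C@@H]2O)CC[C@H]1Br | intermediate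
15 | (1S,2R,4S,5S)-4-bromo-2-[(2S,5R)-5-bromo-2,6,6-trimethyloxan-2-yl]-5-chloro-5-methylcyclohexan-1-ol | CC1(C)O[C@](C)([C@@H]2C[C@H](Br)[C@@](C)(Cl)C[C@@H]2O)CC[C@H]1Br | target

**Totals**
Total step count: 9. Longest linear sequence: 9 steps (1 and 2 to 15; bromide 6 enters in step 3).

**Three steps most likely to fail**

Step 4 (the proposed new bromoetherification). The risks are incomplete facial control by the catalyst, 5-exo closure to the oxolane, and loss of Br+ to the ring alkene. The fallback uses known chemistry and gives up catalyst control: it sets out from 8 and treats it with stoichiometric BDSB (Et2SBr·SbCl5Br, 1.1 equiv) in MeNO2 at −25 °C, or with 2,4,4,6-tetrabromocyclohexa-2,5-dienone in MeNO2. Both are established substrate-controlled 6-endo bromoetherifications for this 3-bromo-2,2,6-trimethyl-oxane ring. They rely only on the chair preference (methyl axial, cyclohexenyl equatorial). The C5 epimer and the oxolane regioisomer are removed by chromatography, and the sequence comes back at 9. No compound outside the list is made (none F0).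

Step 9 (tertiary OH to Br, then halogen interchange). The risks are elimination at the tertiary centre, cleavage of the oxane by the silyl bromide, and an interchange equilibrium that may not lie far enough toward 15; the isomerisation precedent is recalled from memory and the strain estimate is close to neutral. The fallback sets out from 11 and adds the two halogens in one operation by direct anti-bromochlorination with tetrabutylammonium dichlorobromate (or NBS/Et4NCl) in CH2Cl2 at −78 °C. This is expected to favour the wrong facial isomer, so 15 and 14 must be separated from it by HPLC; recovered 14 is heated as in step 9. The sequence comes back at 15. No compound outside the list is made (none F0).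

Step 2 (asymmetric borylation of an aromatisation-prone 1-acylcyclohexa-1,4-diene). The risks are modest ee on this α-branched cyclic enone, incomplete trans equilibration, and isomerisation or aromatisation of the diene. The fallback replaces asymmetric catalysis by an enzymatic resolution and sets out from 3. Borylation with CuCl, NaOt-Bu, 4,5-bis(diphenylphosphino)-9,9-dimethylxanthene, B2pin2 and MeOH, then DBU, gives racemic trans-1-[4-methyl-6-(4,4,5,5-tetramethyl-1,3,2-dioxaborolan-2-yl)cyclohex-3-en-1-yl]ethan-1-one F1. Perborate oxidation gives racemic trans-1-(6-hydroxy-4-methylcyclohex-3-en-1-yl)ethan-1-one F2. Candida antarctica lipase B with vinyl acetate in MTBE acylates the (1R)-alcohol selectively to (1R,6R)-6-acetyl-3-methylcyclohex-3-en-1-yl acetate F3, which is separated from the unreacted (1S,6S)-alcohol. Methanolysis (K2CO3, MeOH, 0 °C) then comes back to the route at 5.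

Further compounds
F1 | step 2 | racemic trans-1-[4-methyl-6-(4,4,5,5-tetramethyl-1,3,2-dioxaborolan-2-yl)cyclohex-3-en-1-yl]ethan-1-one | CC(=O)[C@@H]1CC=C(C)C[C@H]1B1OC(C)(C)C(C)(C)O1.CC(=O)[C@H]1CC=C(C)C[C@@H]1B1OC(C)(C)C(C)(C)O1
F2 | step 2 | racemic trans-1-(6-hydroxy-4-methylcyclohex-3-en-1-yl)ethan-1-one | CC(=O)[C@@H]1CC=C(C)C[C@H]1O.CC(=O)[C@H]1CC=C(C)C[C@@H]1O
F3 | step 2 | (1R,6R)-6-acetyl-3-methylcyclohex-3-en-1-yl acetate | CC(=O)[C@@H]1CC=C(C)C[C@H]1OC(C)=O
F0 | step 4 | none | none
F0 | step 9 | none | none
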